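The runs are calculated from invented constants, noise included.

Take

| run | time / min | target / % | starting material / % |
|---|---|---|---|
| grey | 5.00 | 4.1 | 76.8 |
| grey | 10.0 | 5.7 | 63.2 |
| grey | 15.0 | 6.9 | 53.9 |
| grey | 30.0 | 9.2 | 37.9 |
| grey | 60.0 | 11.2 | 22.9 |
| ochre | 5.00 | 2.9 | 81.7 |
| ochre | 10.0 | 4.9 | 70.9 |
| ochre | 15.0 | 5.9 | 62.7 |
| ochre | 30.0 | 9.3 | 47.6 |
| ochre | 60.0 | 11.6 | 31.8 |

(readings scatter by 0.5 percentage points)

 the two runs first, with the recipes, options and questions that go with them:

in all of them: starting material 0.17 M; reagent 0.136 M; free catalyst 8.5 mM; impurity 8.2 mM
- grey: second substrate 0.34 M; temperature 90 °C; the very flask that is asked about, followed so far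
- ochre: second substrate 0.34 M; temperature 85 °C; run made earlier
- flask: second substrate 0.340 M; temperature 90 °C; time 1.0 h

- elm: at 1.0 h raise the temperature by 15 K, then wait 2.0 h
- ash: change nothing and wait 2.0 h more
- alder: at 1.0 h add reagent, 100 % of the amount charged, then wait 2.0 h
- birch: at 1.0 h take out 90 % of the target then present, then wait 2.0 h
- larch: at 1.0 h add free catalyst, 50.0 % of the amount charged, then wait 2.0 h

- target taken out counts as made
- additions bring no volume worth counting

- target, in percent of the starting material first charged, at 1.0 h
- which option adds most target ("none" when 2 percentage points or less is all one gets) (elm / ash / alder / birch / larch / none)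
- target present, with what was taken out counted in, in percent of the starting material first charged, after elm
- target present, with what was taken out counted in, in percent of the starting material first charged, after larch

I start from how the starting material falls. With x its fraction left, the grey run gives a slope of (reciprocal of x, less its start) over time of 0.0570 /min at 15.0 min and 0.0561 /min at 60.0 min, so its loss goes as x squared. I suppose that the target rate goes as x times the catalyst still working. Dividing one rate by the other removes time and x together, which leaves the target gained per unit fall of ln x:

H = ΔP / ln(x_a / x_b)

I call H the worth of the catalyst, and over the whole grey run it is 7.6 percentage points per unit. Since it follows the working catalyst, it should sink as that catalyst goes. In the grey run it is 16 points over the first 5.00 min and 4 points over the last interval, a quarter, though that last figure rests on a difference of two readings, each with scatter 0.5 points. I read this fall as impurity taking catalyst one for one, since 8.2 mM was charged against 8.5 mM.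

For the grey flask I take the reading 11.2 % as "now". Left alone, x goes to 9.01 % in 2.0 h, so ash gives 3.7 points, and I count birch the same. Supposing impurity mostly gone by then, larch adds half a charge of working catalyst:

H(larch) = H(late) + 50.0 % × H(early) = 12 points

gain = H(larch) × ln(x_now / x_end) = 11 points

That makes 22.1 %, and it beats alder even if the reagent doubled H. For elm, ochre at 85 °C has H = 10 points and slope 0.0357 /min. Carrying both trends over 15 K gives H = 1.7 points and x = 3.29 %, hence 14.5 %.

The forecast gives 11.3 %, larch, 13.3 % after elm and 13.7 % after larch, less than my larch figure, with the remark “Larch is the safest choice, though the margin is small.”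

The flask gives 11.4 %, larch, 14.4 % after elm and 25.3 % after larch, a gain of 14 points against 2.3 points for ash.

    second substrate + free catalyst ⇌ catalyst intermediate B (K = 6.40 /M, k = 5.10 /M/s, Ea = 40.0 kJ/mol, ΔH = −62.0 kJ/mol)
    free catalyst + impurity → spent catalyst (k = 5.00 /M/s, Ea = 62.0 kJ/mol)
    reagent + catalyst intermediate A → free catalyst + target (k = 0.340 /M/s, Ea = 44.0 kJ/mol)
    reagent + catalyst intermediate B → free catalyst + second product (k = 0.0790 /M/s, Ea = 72.0 kJ/mol)
    starting material + catalyst intermediate B ⇌ idle complex, settled at all times (K = 27.0 /M, ΔH = 36.0 kJ/mol)
    starting material + free catalyst ⇌ catalyst intermediate A (K = 16.0 /M, k = 0.580 /M/s, Ea = 77.0 kJ/mol, ΔH = −38.0 kJ/mol)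
    2 starting material → self-condensation product (k = 0.00240 /M/s, Ea = 90.0 kJ/mol)
    (constants at 90 °C)

With the other concentrations as charged, free catalyst has a half-life of 0.28 min against impurity, far shorter than the 2.8 h of reagent through catalyst intermediate A at 0.193 h. At 1.00 h spent catalyst in this flask stands at 93.4 % and impurity at 3.18 % of its charge. Between then and 4.0 h this flask pays 2.3 points per unit, a third of 7.6 points. In the neighbour charged with 0.43 M of starting material, H scaled by the ratio of charges and taken over its 11.0 % left gives 6.63 %, and that neighbour holds 6.47 %.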